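**Retrosynthetic overview**

1. The target comes from the oxolane tetrapivalate 29 by hydride removal of four pivalates. The oxolane is the only ring built in the route and it is closed last.
2. 29 is cut at O1–C2. C2 is benzylic to ring B and para to the ring B ether oxygen, so this bond can form and re-open through a p-alkoxybenzyl cation until ring B sits trans to the C3 hydroxymethyl group. The precursor is the acyclic tetraol 28, used as both C2 epimers.
3. 28 is cut at C2–C(ring B): aldehyde 15 (fragment AB) plus the arylmagnesium reagent from iodide 25 (fragment BC).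
4. In 15, C3 and C4 come from Sharpless epoxidation of the E allylic alcohol 10 and anti opening at C3 by a vinyl copper reagent; the vinyl group becomes the formyl group. 10 comes from but-2-yne-1,4-diol and a vanillin-derived benzylzinc reagent.
5. In 25, C8'' comes from an Evans syn aldol of the ring B aryloxyacetyl imide with vanillin pivalate; Mitsunobu inversion at C7'' gives the erythro side chain.

Key step: step 20

Locants: oxolane O1, C2 (bears ring B), C3 (bears C9H2OH), C4 (tertiary carbinol, bears the ring A benzyl group), C5 (CH2); side chain C7'' (carbinol on ring C), C8'' (aryloxy carbon), C9''.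
Assumption: 4-iodo-2-methoxyphenol replaces the bromide as ring B source, because only the iodide should undergo halogen–magnesium exchange below 0 °C next to pivalates; the C9 hydroxyl is carried free through the ring closure, where it could only close a four-membered ring.

**Route**

Step 1
Reactants: 1 vanillin
Product: 2 4-formyl-2-methoxyphenyl pivalate
Conditions: PivCl, Et3N, DMAP (cat.), CH2Cl2, 0 → 25 °C
Reagents that add atoms: pivaloyl chloride, CC(C)(C)C(=O)Cl
Why: DMAP-catalysed O-acylation of the only hydroxyl group (phenol esterification) should give the pivalate that later deactivates rings A and C.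

Step 2
Reactants: 2 4-formyl-2-methoxyphenyl pivalate
Product: 3 4-(hydroxymethyl)-2-methoxyphenyl pivalate
Conditions: NaBH4, THF/EtOH, 0 °C
Reagents that add atoms: none
Why: Borohydride reduction of the aldehyde is chemoselective because the hindered aryl pivalate is not reduced at 0 °C.

Step 3
Reactants: 3 4-(hydroxymethyl)-2-methoxyphenyl pivalate
Product: 4 4-(chloromethyl)-2-methoxyphenyl pivalate
Conditions: SOCl2, CH2Cl2, 0 → 25 °C
Reagents that add atoms: thionyl chloride, O=S(Cl)Cl
Why: Deoxychlorination of a benzylic alcohol through its chlorosulfite is fast and leaves the ester untouched.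

Step 4
Reactants: 5 but-2-yne-1,4-diol
Product: 6 4-[(tert-butyldimethylsilyl)oxy]but-2-yn-1-ol
Conditions: TBSCl (1 equiv), imidazole, 5 (3 equiv), DMF, 0 → 25 °C
Reagents that add atoms: tert-butyldimethylsilyl chloride, CC(C)(C)[Si](C)(C)Cl
Why: Statistical monosilylation of a symmetric diol used in excess should give mainly the mono ether.

Step 5
Reactants: 6 4-[(tert-butyldimethylsilyl)oxy]but-2-yn-1-ol
Product: 8 (2Z)-4-[(tert-butyldimethylsilyl)oxy]-3-iodobut-2-en-1-ol, via cyclic sodium alkenylalanate 7 (not isolated)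
Conditions: NaAlH2(OCH2CH2OMe)2 (Red-Al), THF, 0 °C; then I2, THF, −78 → 0 °C
Reagents that add atoms: iodine, II; sodium bis(2-methoxyethoxy)aluminium dihydride, [Na+].COCCO[AlH2-]OCCOC (in 7 only)
Why: Hydroxyl-directed trans hydroalumination of the propargylic alcohol puts aluminium on the carbon remote from the free hydroxyl, and iodinolysis with retention should give the Z iodide whose geometry later fixes the C3/C4 relationship.

Step 6
Reactants: 4 4-(chloromethyl)-2-methoxyphenyl pivalate; 8 (2Z)-4-[(tert-butyldimethylsilyl)oxy]-3-iodobut-2-en-1-ol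
Product: 10 4-[(2E)-2-{[(tert-butyldimethylsilyl)oxy]methyl}-4-hydroxybut-2-en-1-yl]-2-methoxyphenyl pivalate, via benzylzinc chloride 9 (not isolated)
Conditions: 4, Zn dust, LiCl, THF, 25 °C (gives 9, 2.2 equiv); then 8, Pd(OAc)2 (2 mol%), SPhos (4 mol%), THF, 25 °C
Reagents that add atoms: zinc, [Zn] (in 9 only)
Why: LiCl-promoted zinc insertion gives an ester-tolerant benzylzinc reagent, and Negishi coupling with the alkenyl iodide proceeds with retention of geometry and faster than protonation by the free hydroxyl, so the benzyl group should end cis to the CH2OH group.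

Step 7
Reactants: 10 the E allylic alcohol from step 6
Product: 11 4-{[(2R,3R)-2-{[(tert-butyldimethylsilyl)oxy]methyl}-3-(hydroxymethyl)oxiran-2-yl]methyl}-2-methoxyphenyl pivalate
Conditions: Ti(OiPr)4 (10 mol%), D-(−)-diisopropyl tartrate (12 mol%), tBuOOH, 4 Å MS, CH2Cl2, −20 °C
Reagents that add atoms: tert-butyl hydroperoxide, CC(C)(C)OO
Why: Sharpless asymmetric epoxidation of a 3,3-disubstituted allylic alcohol, in which the D-(−)-tartrate ligand should direct oxygen to the face that gives the (2R,3R) epoxide (the enantiomeric series to the 2S epoxides from L-(+)-tartrate), sets C4 in its final configuration and C3 in the configuration that the next step inverts.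

Step 8
Reactants: 11 the (2R,3R) epoxy alcohol
Product: 12 4-[(2S,3S)-2-{[(tert-butyldimethylsilyl)oxy]methyl}-2-hydroxy-3-(hydroxymethyl)pent-4-en-1-yl]-2-methoxyphenyl pivalate
Conditions: CH2=CHMgBr (4 equiv), CuI (20 mol%), THF/Et2O, −40 → −20 °C
Reagents that add atoms: vinylmagnesium bromide, C=C[Mg]Br
Why: Copper-catalysed SN2 opening of the 2,3-epoxy alcohol can only occur at the secondary carbon because the other epoxide carbon is fully substituted, so anti attack with inversion should set the final C3 configuration while the C4–O bond is untouched.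

Step 9
Reactants: 12 the 1,3-diol from step 8
Product: 13 4-{[(4S,5S)-2,2-di-tert-butyl-4-{[(tert-butyldimethylsilyl)oxy]methyl}-5-ethenyl-1,3,2-dioxasilinan-4-yl]methyl}-2-methoxyphenyl pivalate
Conditions: tBu2Si(OTf)2, 2,6-lutidine, CH2Cl2, 0 °C
Reagents that add atoms: di-tert-butylsilyl bis(trifluoromethanesulfonate), CC(C)(C)[Si](OS(=O)(=O)C(F)(F)F)(OS(=O)(=O)C(F)(F)F)C(C)(C)C
Why: Silylene formation across the primary C9 and tertiary C4 hydroxyls (silyl triflate silylation of a 1,3-diol) removes every acidic proton and the free β-hydroxyl, so the later aldehyde should neither quench the aryl metal nor undergo retro-aldol cleavage.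

Step 10
Reactants: 13 the vinyl silylene
Product: 15 4-{[(4S,5S)-2,2-di-tert-butyl-4-{[(tert-butyldimethylsilyl)oxy]methyl}-5-formyl-1,3,2-dioxasilinan-4-yl]methyl}-2-methoxyphenyl pivalate, via secondary ozonide 14 (not isolated)
Conditions: O3, CH2Cl2, −78 °C; then PPh3, −78 → 20 °C
Reagents that add atoms: ozone, [O-][O+]=O
Why: Ozonolysis with reductive work-up cleaves the terminal alkene much faster than the acylated guaiacyl ring is attacked, and the neutral conditions should leave the α-stereocentre C3 intact.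

Step 11
Reactants: 16 4-iodo-2-methoxyphenol
Product: 17 (4-iodo-2-methoxyphenoxy)acetic acid
Conditions: BrCH2CO2H, NaOH, H2O, reflux; then HCl
Reagents that add atoms: bromoacetic acid, OC(=O)CBr
Why: Williamson ether synthesis between the phenoxide and bromoacetate is a standard route to aryloxyacetic acids and does not touch the aryl iodide.

Step 12
Reactants: 17 (4-iodo-2-methoxyphenoxy)acetic acid
Product: 19 (4S)-4-benzyl-3-[(4-iodo-2-methoxyphenoxy)acetyl]-1,3-oxazolidin-2-one, via mixed pivalic anhydride 18 (not isolated)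
Conditions: PivCl, Et3N, THF, −20 °C (gives 18); then (S)-4-benzyl-1,3-oxazolidin-2-one, LiCl, −20 → 25 °C
Reagents that add atoms: (S)-4-benzyl-1,3-oxazolidin-2-one, O=C1N[C@@H](Cc2ccccc2)CO1; pivaloyl chloride, CC(C)(C)C(=O)Cl (in 18 only)
Why: N-acylation of the oxazolidinone through the mixed anhydride occurs at the less hindered aryloxyacetyl carbonyl.

Step 13
Reactants: 19 the aryloxyacetyl imide; 2 4-formyl-2-methoxyphenyl pivalate
Product: 21 (4S)-4-benzyl-3-{(2S,3R)-3-hydroxy-2-(4-iodo-2-methoxyphenoxy)-3-[3-methoxy-4-(pivaloyloxy)phenyl]propanoyl}-1,3-oxazolidin-2-one, via Z dibutylboron enolate 20 (not isolated)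
Conditions: Bu2BOTf, iPr2NEt, CH2Cl2, −78 → 0 °C (gives 20); then 2, −78 → 0 °C; then pH 7 buffer, MeOH, H2O2, 0 °C
Reagents that add atoms: dibutylboron triflate, CCCCB(CCCC)OS(=O)(=O)C(F)(F)F (in 20 only)
Why: Evans syn aldol reaction of the Z boron enolate through a Zimmerman–Traxler chair, with the auxiliary benzyl group shielding one enolate face, should set C8'' in its final R configuration and C7'' as the threo (R) carbinol.

Step 14
Reactants: 21 the syn aldol adduct
Product: 22 4-[(1R,2R)-1,3-dihydroxy-2-(4-iodo-2-methoxyphenoxy)propyl]-2-methoxyphenyl pivalate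
Conditions: NaBH4, THF/H2O, 0 → 25 °C
Reagents that add atoms: none
Why: Borohydride attacks the activated exocyclic imide carbonyl and reduces it to the primary alcohol (reductive auxiliary cleavage) without breaking a bond at C7'' or C8''.

Step 15
Reactants: 22 the threo diol
Product: 23 (1S,2R)-2-(4-iodo-2-methoxyphenoxy)-1-[3-methoxy-4-(pivaloyloxy)phenyl]propane-1,3-diyl bis(4-nitrobenzoate)
Conditions: 4-O2NC6H4CO2H (2.6 equiv), PPh3, iPrO2CN=NCO2iPr (DIAD), THF, 0 → 25 °C
Reagents that add atoms: 4-nitrobenzoic acid, OC(=O)c1ccc(cc1)[N+](=O)[O-]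
Why: In the Mitsunobu reaction the primary hydroxyl is esterified and the benzylic C7'' hydroxyl is displaced by carboxylate with SN2 inversion, helped by the weakly donating p-pivaloyloxy ring C, which should convert the threo into the erythro (7''S,8''R) series.

Step 16
Reactants: 23 the erythro bis(4-nitrobenzoate)
Product: 24 (1S,2R)-1-(4-hydroxy-3-methoxyphenyl)-2-(4-iodo-2-methoxyphenoxy)propane-1,3-diol
Conditions: K2CO3, MeOH, 0 → 25 °C; NH4Cl work-up
Reagents that add atoms: none
Why: Base-mediated methanolysis (transesterification) removes both nitrobenzoates and the aryl pivalate without touching either stereocentre.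

Step 17
Reactants: 24 the erythro triol
Product: 25 (1S,2R)-2-(4-iodo-2-methoxyphenoxy)-1-[3-methoxy-4-(pivaloyloxy)phenyl]propane-1,3-diyl dipivalate
Conditions: PivCl, pyridine, DMAP (cat.), CH2Cl2, 0 → 40 °C
Reagents that add atoms: pivaloyl chloride, CC(C)(C)C(=O)Cl
Why: Exhaustive DMAP-catalysed acylation installs three pivalates that resist organomagnesium reagents and later keep C7'' and ring C from ionising.

Step 18
Reactants: 25 the fragment BC iodide; 15 the fragment AB aldehyde
Product: 27 silylene-protected carbinol (ring B of 25 joined at its former C–I carbon to the former formyl carbon of 15; both epimers at the new C2 carbinol), via arylmagnesium chloride 26 (not isolated)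
Conditions: 25 (1.3 equiv), iPrMgCl·LiCl, THF, −20 → 0 °C (gives 26); then 15, THF, −40 → 0 °C
Reagents that add atoms: isopropylmagnesium chloride–lithium chloride, CC(C)[Mg]Cl.[Li+].[Cl-] (Mg and Cl in 26 only)
Why: Iodine–magnesium exchange should be faster than attack on the hindered pivalates below 0 °C, and Grignard 1,2-addition to the aldehyde forms the C2–aryl bond, with both C2 epimers expected and both usable.

Step 19
Reactants: 27 the silylene-protected carbinol
Product: 28 seco-tetraol tetrapivalate (free hydroxyls at C2, C4, C5 and C9; both C2 epimers)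
Conditions: HF·pyridine, pyridine, THF, 0 → 25 °C
Reagents that add atoms: none
Why: Fluoride-driven desilylation removes the silylene and the TBS ether under pyridine-buffered conditions that should spare the pivalates; any premature ionisation at C2 would only lead on to 29.

Step 20
Reactants: 28 seco-tetraol tetrapivalate
Product: 29 oxolane tetrapivalate, (2S,3R,4S) in the locants above
Conditions: (1S)-(+)-camphor-10-sulfonic acid (10 mol%), CH2Cl2, 0 → 25 °C
Reagents that add atoms: none
Why: The sulfonic acid protonates the ring B benzylic hydroxyl of either C2 epimer, and loss of water gives a p-alkoxybenzyl cation delocalised onto the ring B ether oxygen, which the C5 primary hydroxyl captures to form the O1–C2 bond. The closest known reaction type is the acid-mediated cyclodehydration of 1-aryl-1,4-diols to 2-aryl oxolanes used for furanoid lignans. The oxolane closes in the 5-exo-trig mode; closure through O4 or O9 would give four-membered rings, and the six-membered carbocycle from attack of ring A is slowed by the ring A pivalate. The new C2 stereocentre is set under thermodynamic control by the fixed C3 and C4 centres, because the benzylic ether re-ionises under the same acid, so both carbinol epimers and any cis ether should drain to the isomer with ring B trans to the C3 hydroxymethyl group and trans to the C4 benzyl group. The step needs ionisation at C2 only, which is secured by the pivalates on O7'' and on the ring C and ring A phenols; the free C9 hydroxyl is harmless.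

Step 21
Reactants: 29 oxolane tetrapivalate
Product: 30 target, (3S,4R,5S)-5-(4-{[(1S,2R)-1,3-dihydroxy-1-(4-hydroxy-3-methoxyphenyl)propan-2-yl]oxy}-3-methoxyphenyl)-3-[(4-hydroxy-3-methoxyphenyl)methyl]-4-(hydroxymethyl)oxolan-3-ol
Conditions: LiAlH4 (excess), THF, 0 °C; then aqueous KNaC4H4O6 work-up at about pH 7
Reagents that add atoms: none
Why: Hydride reduction of esters cleaves the four pivalates as neopentyl alcohol while ethers and all five stereocentres are untouched, and the neutral tartrate work-up avoids acid at the two benzylic C–O bonds.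

**Compound list**

1 | vanillin | COc1cc(C=O)ccc1O | starting material
2 | 4-formyl-2-methoxyphenyl pivalate | COc1cc(C=O)ccc1OC(=O)C(C)(C)C | intermediate
3 | 4-(hydroxymethyl)-2-methoxyphenyl pivalate | COc1cc(CO)ccc1OC(=O)C(C)(C)C | intermediate
4 | 4-(chloromethyl)-2-methoxyphenyl pivalate | COc1cc(CCl)ccc1OC(=O)C(C)(C)C | intermediate
5 | but-2-yne-1,4-diol | OCC#CCO | starting material
6 | 4-[(tert-butyldimethylsilyl)oxy]but-2-yn-1-ol | OCC#CCO[Si](C)(C)C(C)(C)C | intermediate
7 | cyclic sodium alkenylalanate from 6 (aluminium on the carbon bearing CH2OTBS, two 2-methoxyethoxy ligands; not isolated) | [Na+].COCCO[Al-]1(OCCOC)OCC=C1CO[Si](C)(C)C(C)(C)C | intermediate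
8 | (2Z)-4-[(tert-butyldimethylsilyl)oxy]-3-iodobut-2-en-1-ol | OC/C=C(\I)CO[Si](C)(C)C(C)(C)C | intermediate
9 | [3-methoxy-4-(pivaloyloxy)benzyl]zinc chloride (not isolated) | COc1cc(C[Zn]Cl)ccc1OC(=O)C(C)(C)C | intermediate
10 | 4-[(2E)-2-{[(tert-butyldimethylsilyl)oxy]methyl}-4-hydroxybut-2-en-1-yl]-2-methoxyphenyl pivalate | COc1cc(C/C(CO[Si](C)(C)C(C)(C)C)=C\CO)ccc1OC(=O)C(C)(C)C | intermediate
11 | 4-{[(2R,3R)-2-{[(tert-butyldimethylsilyl)oxy]methyl}-3-(hydroxymethyl)oxiran-2-yl]methyl}-2-methoxyphenyl pivalate | COc1cc(C[C@]2(CO[Si](C)(C)C(C)(C)C)O[C@@H]2CO)ccc1OC(=O)C(C)(C)C | intermediate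
12 | 4-[(2S,3S)-2-{[(tert-butyldimethylsilyl)oxy]methyl}-2-hydroxy-3-(hydroxymethyl)pent-4-en-1-yl]-2-methoxyphenyl pivalate | COc1cc(C[C@@](O)(CO[Si](C)(C)C(C)(C)C)[C@H](CO)C=C)ccc1OC(=O)C(C)(C)C | intermediate
13 | 4-{[(4S,5S)-2,2-di-tert-butyl-4-{[(tert-butyldimethylsilyl)oxy]methyl}-5-ethenyl-1,3,2-dioxasilinan-4-yl]methyl}-2-methoxyphenyl pivalate | COc1cc(C[C@]2(CO[Si](C)(C)C(C)(C)C)O[Si](C(C)(C)C)(C(C)(C)C)OC[C@@H]2C=C)ccc1OC(=O)C(C)(C)C | intermediate
14 | secondary ozonide of 13 (1,2,4-trioxolan-3-yl in place of ethenyl, mixture at the ozonide carbon; not isolated) | COc1cc(C[C@]2(CO[Si](C)(C)C(C)(C)C)O[Si](C(C)(C)C)(C(C)(C)C)OC[C@@H]2C3OCOO3)ccc1OC(=O)C(C)(C)C | intermediate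
15 | 4-{[(4S,5S)-2,2-di-tert-butyl-4-{[(tert-butyldimethylsilyl)oxy]methyl}-5-formyl-1,3,2-dioxasilinan-4-yl]methyl}-2-methoxyphenyl pivalate | COc1cc(C[C@]2(CO[Si](C)(C)C(C)(C)C)O[Si](C(C)(C)C)(C(C)(C)C)OC[C@@H]2C=O)ccc1OC(=O)C(C)(C)C | intermediate
16 | 4-iodo-2-methoxyphenol | COc1cc(I)ccc1O | starting material
17 | (4-iodo-2-methoxyphenoxy)acetic acid | COc1cc(I)ccc1OCC(=O)O | intermediate
18 | (4-iodo-2-methoxyphenoxy)acetic pivalic anhydride (not isolated) | COc1cc(I)ccc1OCC(=O)OC(=O)C(C)(C)C | intermediate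
19 | (4S)-4-benzyl-3-[(4-iodo-2-methoxyphenoxy)acetyl]-1,3-oxazolidin-2-one | COc1cc(I)ccc1OCC(=O)N2[C@@H](Cc3ccccc3)COC2=O | intermediate
20 | Z dibutylboron enolate of 19 (not isolated) | COc1cc(I)ccc1O/C=C(\OB(CCCC)CCCC)N2[C@@H](Cc3ccccc3)COC2=O | intermediate
21 | (4S)-4-benzyl-3-{(2S,3R)-3-hydroxy-2-(4-iodo-2-methoxyphenoxy)-3-[3-methoxy-4-(pivaloyloxy)phenyl]propanoyl}-1,3-oxazolidin-2-one | COc1cc(I)ccc1O[C@H](C(=O)N2[C@@H](Cc3ccccc3)COC2=O)[C@H](O)c4ccc(OC(=O)C(C)(C)C)c(OC)c4 | intermediate
22 | 4-[(1R,2R)-1,3-dihydroxy-2-(4-iodo-2-methoxyphenoxy)propyl]-2-methoxyphenyl pivalate (threo) | COc1cc(I)ccc1O[C@H](CO)[C@H](O)c2ccc(OC(=O)C(C)(C)C)c(OC)c2 | intermediate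
23 | (1S,2R)-2-(4-iodo-2-methoxyphenoxy)-1-[3-methoxy-4-(pivaloyloxy)phenyl]propane-1,3-diyl bis(4-nitrobenzoate) (erythro) | COc1cc(I)ccc1O[C@H](COC(=O)c2ccc(cc2)[N+](=O)[O-])[C@@H](OC(=O)c3ccc(cc3)[N+](=O)[O-])c4ccc(OC(=O)C(C)(C)C)c(OC)c4 | intermediate
24 | (1S,2R)-1-(4-hydroxy-3-methoxyphenyl)-2-(4-iodo-2-methoxyphenoxy)propane-1,3-diol | COc1cc(I)ccc1O[C@H](CO)[C@@H](O)c2ccc(O)c(OC)c2 | intermediate
25 | (1S,2R)-2-(4-iodo-2-methoxyphenoxy)-1-[3-methoxy-4-(pivaloyloxy)phenyl]propane-1,3-diyl dipivalate | COc1cc(I)ccc1O[C@H](COC(=O)C(C)(C)C)[C@@H](OC(=O)C(C)(C)C)c2ccc(OC(=O)C(C)(C)C)c(OC)c2 | intermediate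
26 | arylmagnesium chloride from 25 (MgCl in place of iodine; not isolated) | COc1cc([Mg]Cl)ccc1O[C@H](COC(=O)C(C)(C)C)[C@@H](OC(=O)C(C)(C)C)c2ccc(OC(=O)C(C)(C)C)c(OC)c2 | intermediate
27 | 4-{[(4S,5R)-2,2-di-tert-butyl-4-{[(tert-butyldimethylsilyl)oxy]methyl}-5-[hydroxy(aryl)methyl]-1,3,2-dioxasilinan-4-yl]methyl}-2-methoxyphenyl pivalate, aryl = 3-methoxy-4-{[(1S,2R)-1,3-bis(pivaloyloxy)-1-[3-methoxy-4-(pivaloyloxy)phenyl]propan-2-yl]oxy}phenyl, both carbinol epimers | COc1cc(C[C@]2(CO[Si](C)(C)C(C)(C)C)O[Si](C(C)(C)C)(C(C)(C)C)OC[C@@H]2C(O)c3ccc(O[C@H](COC(=O)C(C)(C)C)[C@@H](OC(=O)C(C)(C)C)c4ccc(OC(=O)C(C)(C)C)c(OC)c4)c(OC)c3)ccc1OC(=O)C(C)(C)C | intermediate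
28 | seco-tetraol tetrapivalate: 4-[(2S,3R)-2,4-dihydroxy-2-(hydroxymethyl)-3-[hydroxy(aryl)methyl]butyl]-2-methoxyphenyl pivalate, aryl as in 27, both carbinol epimers | COc1cc(C[C@@](O)(CO)[C@H](CO)C(O)c3ccc(O[C@H](COC(=O)C(C)(C)C)[C@@H](OC(=O)C(C)(C)C)c4ccc(OC(=O)C(C)(C)C)c(OC)c4)c(OC)c3)ccc1OC(=O)C(C)(C)C | intermediate
29 | oxolane tetrapivalate: 4-{[(3S,4R,5S)-3-hydroxy-4-(hydroxymethyl)-5-aryloxolan-3-yl]methyl}-2-methoxyphenyl pivalate, aryl as in 27 | COc1cc(C[C@@]2(O)CO[C@H](c3ccc(O[C@H](COC(=O)C(C)(C)C)[C@@H](OC(=O)C(C)(C)C)c4ccc(OC(=O)C(C)(C)C)c(OC)c4)c(OC)c3)[C@H]2CO)ccc1OC(=O)C(C)(C)C | intermediate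
30 | (3S,4R,5S)-5-(4-{[(1S,2R)-1,3-dihydroxy-1-(4-hydroxy-3-methoxyphenyl)propan-2-yl]oxy}-3-methoxyphenyl)-3-[(4-hydroxy-3-methoxyphenyl)methyl]-4-(hydroxymethyl)oxolan-3-ol | COc1cc(C[C@@]2(O)CO[C@H](c3ccc(O[C@H](CO)[C@@H](O)c4ccc(O)c(OC)c4)c(OC)c3)[C@H]2CO)ccc1O | target

**Step count**

Total steps: 21. Longest linear sequence: 12 steps (1, 2, 3, 6, 7, 8, 9, 10, 18, 19, 20, 21, from vanillin).

**Steps most likely to fail**

Step 18. The iodine–magnesium exchange on the electron-rich ring B may be slower than attack of the isopropyl or aryl Grignard reagent on the aryl pivalates, and the hindered aldehyde may be enolised, eroding C3, instead of being attacked. The fallback replaces the organomagnesium route by a chromium-mediated Barbier coupling (Nozaki–Hiyama–Kishi reaction). It sets out from 25 and 15, which are stirred together with CrCl2 (excess, divalent chromium) and NiCl2 (catalytic) in DMF/THF at 25 °C. Zerovalent nickel formed in the flask should insert into the C–I bond and pass the aryl group to chromium. The resulting non-basic arylchromium dichloride F1 (trivalent chromium) should add to the aldehyde without touching the esters or the α-stereocentre. The fallback comes back to the route at 27.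

Step 20. Under protic acid the cation may be attacked irreversibly by the ring A carbon para to its methoxy group, giving a six-membered carbocycle, before the cis ether has drained to the trans ether; on long exposure C7'' may also begin to ionise. The fallback moves the ionisation from the free carbinol to a preformed benzylic ester and from a Brønsted acid to a Lewis acid at low temperature. It sets out from 27. Ac2O, DMAP and pyridine should give the C2 acetate F2 (both epimers), and HF·pyridine with pyridine should remove the silicon groups to give the triol acetate F3. Sc(OTf)3 (5 mol%) in CH2Cl2 at −40 → −20 °C should then ionise the benzylic acetate (metal-triflate-catalysed benzylic substitution), so that the C5 hydroxyl closes the same O1–C2 bond under conditions where oxygen capture far outruns arene attack. The fallback comes back to the route at 29.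

Step 15. At the hindered benzylic C7'' the alkoxyphosphonium ion may eliminate toward the enol ether or collapse through an ion pair with partial retention, so that inversion is incomplete. The fallback corrects C7'' by oxidation and reagent-controlled reduction instead of substitution. It sets out from 22. PivCl (1.05 equiv) and pyridine at −20 °C should acylate only the primary hydroxyl to give the threo alcohol F4. Dess–Martin periodinane should give the aryl ketone F5 without touching C8''. Corey–Bakshi–Shibata reduction with (S)-2-methyl-CBS-oxazaborolidine and BH3·SMe2 at −20 °C, taking the aryl group as the larger ketone substituent, should give the (7''S) erythro alcohol F6. PivCl, DMAP and pyridine then give 25, where the fallback rejoins the route.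

**Further compounds**

F1 | step 18 | arylchromium dichloride from 25 (CrCl2 in place of iodine) | COc1cc([Cr](Cl)Cl)ccc1O[C@H](COC(=O)C(C)(C)C)[C@@H](OC(=O)C(C)(C)C)c2ccc(OC(=O)C(C)(C)C)c(OC)c2
F2 | step 20 | C2 acetate of 27 (both epimers) | COc1cc(C[C@]2(CO[Si](C)(C)C(C)(C)C)O[Si](C(C)(C)C)(C(C)(C)C)OC[C@@H]2C(OC(C)=O)c3ccc(O[C@H](COC(=O)C(C)(C)C)[C@@H](OC(=O)C(C)(C)C)c4ccc(OC(=O)C(C)(C)C)c(OC)c4)c(OC)c3)ccc1OC(=O)C(C)(C)C
F3 | step 20 | seco-triol C2 acetate tetrapivalate (free hydroxyls at C4, C5 and C9; both epimers) | COc1cc(C[C@@](O)(CO)[C@H](CO)C(OC(C)=O)c3ccc(O[C@H](COC(=O)C(C)(C)C)[C@@H](OC(=O)C(C)(C)C)c4ccc(OC(=O)C(C)(C)C)c(OC)c4)c(OC)c3)ccc1OC(=O)C(C)(C)C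
F4 | step 15 | (2R,3R)-3-hydroxy-2-(4-iodo-2-methoxyphenoxy)-3-[3-methoxy-4-(pivaloyloxy)phenyl]propyl pivalate (threo) | COc1cc(I)ccc1O[C@H](COC(=O)C(C)(C)C)[C@H](O)c2ccc(OC(=O)C(C)(C)C)c(OC)c2
F5 | step 15 | (2R)-2-(4-iodo-2-methoxyphenoxy)-3-[3-methoxy-4-(pivaloyloxy)phenyl]-3-oxopropyl pivalate | COc1cc(I)ccc1O[C@H](COC(=O)C(C)(C)C)C(=O)c2ccc(OC(=O)C(C)(C)C)c(OC)c2
F6 | step 15 | (2R,3S)-3-hydroxy-2-(4-iodo-2-methoxyphenoxy)-3-[3-methoxy-4-(pivaloyloxy)phenyl]propyl pivalate (erythro) | COc1cc(I)ccc1O[C@H](COC(=O)C(C)(C)C)[C@@H](O)c2ccc(OC(=O)C(C)(C)C)c(OC)c2
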